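**Plan**
1. The target is numbered as an oxolane: O1, C2H2, C3 (OH and 4-hydroxy-3-methoxybenzyl), C4 (CH2OH), C5 (4-hydroxy-3-methoxyphenyl); configuration 3S,4R,5S.
2. Retrosynthetic cuts, in order: the three O–benzyl bonds; the aryl–CH2 bond of the C3 benzyl group (aryl Grignard plus spiro-epoxide); the C3–O bond (epoxidation of a C3 methylidene group made from a C3 ketone); the ring bond C4–C5; the acetal bonds at C5.
3. Forward: O-benzylvanillin and 4-(benzyloxy)but-2-yn-1-ol are joined as a mixed methyl acetal (C5–O1); the only ring then closes at C4–C5 by gold-catalysed transfer of the methoxy group from the acetal carbon to the alkyne; ketone, methylidene, epoxide and the second aryl ring follow at C3.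
4. Enabling feature: C5 is a benzylic carbon bound to ring oxygen O1 and to an electron-rich 4-alkoxy-3-methoxyphenyl ring, so an acetal there ionises to a stabilised oxocarbenium ion; C4 and C3 are the two carbons of a but-2-yne-1,4-diol unit, and C3, which must carry oxygen, is where the migrating alkoxy group lands.
5. Stereochemistry: C5 from the chiral bisphosphine–digold catalyst in the ring closure; C4 by equilibration of the ketone α-centre trans to the aryl group; C3 by epoxidation of the exocyclic alkene on the face opposite the C4 substituent.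

Key step: step 3

Abbreviations: Ar = 4-(benzyloxy)-3-methoxyphenyl; Bn = benzyl; DTBM-MeO-BIPHEP = 2,2′-bis[bis(3,5-di-tert-butyl-4-methoxyphenyl)phosphino]-6,6′-dimethoxy-1,1′-biphenyl.
The enantiomer of DTBM-MeO-BIPHEP(AuCl)2 is chosen by a trial run so that it delivers the (2R)-configured 6.

Step 1
Reactants: 1 4-(benzyloxy)-3-methoxybenzaldehyde
Product: 2 1-(benzyloxy)-4-(dimethoxymethyl)-2-methoxybenzene
Conditions: HC(OMe)3, MeOH, PPTS (cat.), rt
Reagents that add atoms: trimethyl orthoformate, COC(OC)OC; methanol, CO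
Why: Acid-catalysed acetalisation of an aromatic aldehyde, driven to completion by the orthoformate as water scavenger; no stereocentre is formed.

Step 2
Reactants: 2 1-(benzyloxy)-4-(dimethoxymethyl)-2-methoxybenzene, 3 4-(benzyloxy)but-2-yn-1-ol
Product: 5 1-(benzyloxy)-4-({[4-(benzyloxy)but-2-yn-1-yl]oxy}(methoxy)methyl)-2-methoxybenzene (racemic at the acetal carbon), via collidinium triflate salt 4 (not isolated)
Conditions: TESOTf, 2,4,6-collidine, CH2Cl2, 0 °C; then 3, 0 °C → rt
Reagents that add atoms: none
Why: Mixed-acetal synthesis by silyl triflate/collidine activation, in which one methoxy group of the dimethyl acetal is exchanged for a collidinium leaving group that the propargylic alcohol displaces under non-acidic conditions; the acetal carbon is formed as a racemate and becomes planar again in step 3.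

Step 3
Reactants: 5 1-(benzyloxy)-4-({[4-(benzyloxy)but-2-yn-1-yl]oxy}(methoxy)methyl)-2-methoxybenzene
Product: 6 (2R)-2-[4-(benzyloxy)-3-methoxyphenyl]-3-[(benzyloxy)methyl]-4-methoxy-2,5-dihydrofuran
Conditions: DTBM-MeO-BIPHEP(AuCl)2 (2.5 mol %, antipode chosen for the (2R) product), AgNTf2 (5 mol %), 4 Å MS, CH2Cl2, −20 °C
Reagents that add atoms: none
Why: Proposed new method: the cationic gold centre binds the alkyne, the acetal methoxy oxygen adds anti to gold at the nearer alkyne carbon (5-exo-dig), and the resulting methyloxonium ion breaks its bond to the benzylic carbon to give an (E)-oxocarbenium ion (stabilised by the future ring oxygen and by the Ar ring) tethered to a 2-methoxyalkenylgold unit, whose gold-bearing carbon attacks the cationic carbon before gold is released. The closest known reaction type is the gold-catalysed carboalkoxylation of alkynes by acetals, which is enantioselective with this bisphosphine–digold catalyst for carbon-tethered benzylic dimethyl acetals, together with the gold-triggered alkoxy-transfer cyclisation of homopropargylic mixed acetals to cyclic enol ethers. The dihydrofuran ring closes by C–C bond formation in a 5-endo-trig mode with respect to the alkenylgold C=C (the O=C+ bond lies in the ring as well), the mode of Petasis–Ferrier ring contractions. The single new stereocentre, the benzylic C2, is set by the chiral bisphosphine on the gold-bound nucleophile, which selects one face of the planar oxocarbenium ion; because the racemic acetal carbon is flattened in that ion, both enantiomers of 5 should converge on one product. The step needs regioselectivity (only the methoxy oxygen can reach the alkyne through a five-membered transition state, secured by the two-atom O–CH2 tether), chemoselectivity over a 1,5-hydride shift from the acetal C–H to the activated alkyne and over attack by the arene (heteroatom attack should be faster at −20 °C), and ion-pair collapse at carbon, which is the only closure that gives an unstrained ring.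

Step 4
Reactants: 6 (2R)-2-[4-(benzyloxy)-3-methoxyphenyl]-3-[(benzyloxy)methyl]-4-methoxy-2,5-dihydrofuran
Product: 8 (4R,5S)-5-[4-(benzyloxy)-3-methoxyphenyl]-4-[(benzyloxy)methyl]oxolan-3-one (trans), via cis-ketone 7 (not isolated)
Conditions: (CO2H)2, THF–H2O, 0 °C; then DBU (5 mol %), CH2Cl2, 0 °C
Reagents that add atoms: water, O
Why: Enol ether hydrolysis followed by base-mediated α-epimerisation: C-protonation should occur mainly on the face opposite the aryl group (cis ketone 7), and brief enolisation then moves the α-stereocentre to the more stable trans arrangement of aryl and benzyloxymethyl groups (thermodynamic control) without touching the benzylic centre.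

Step 5
Reactants: 8 (4R,5S)-5-[4-(benzyloxy)-3-methoxyphenyl]-4-[(benzyloxy)methyl]oxolan-3-one
Product: 9 (2S,3R)-2-[4-(benzyloxy)-3-methoxyphenyl]-3-[(benzyloxy)methyl]-4-methylideneoxolane
Conditions: Ph3PCH3Br, KHMDS, THF, 0 °C; then 8, −78 → 0 °C
Reagents that add atoms: methyltriphenylphosphonium bromide, C[P+](c1ccccc1)(c1ccccc1)c1ccccc1.[Br-]
Why: Wittig methylenation with the non-stabilised ylide, which should be fast on a five-membered ketone at low temperature; no stereocentre is formed and the α-centre already has its stable trans configuration.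

Step 6
Reactants: 9 (2S,3R)-2-[4-(benzyloxy)-3-methoxyphenyl]-3-[(benzyloxy)methyl]-4-methylideneoxolane
Product: 10 (3R,6S,7R)-6-[4-(benzyloxy)-3-methoxyphenyl]-7-[(benzyloxy)methyl]-1,5-dioxaspiro[2.4]heptane
Conditions: mCPBA, NaHCO3, CH2Cl2, 0 °C
Reagents that add atoms: 3-chloroperbenzoic acid, OOC(=O)c1cccc(Cl)c1
Why: Prilezhaev epoxidation under buffered conditions; the peracid should attack the exocyclic alkene on the ring face opposite the adjacent benzyloxymethyl group (the aryl group two ring atoms away is pseudo-equatorial and shields little), so the epoxide oxygen ends trans to CH2OBn and cis to the aryl group, which is the face a carbon nucleophile would have taken at the ketone stage.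

Step 7
Reactants: 10 (3R,6S,7R)-6-[4-(benzyloxy)-3-methoxyphenyl]-7-[(benzyloxy)methyl]-1,5-dioxaspiro[2.4]heptane, 11 1-(benzyloxy)-4-bromo-2-methoxybenzene
Product: 13 (3S,4R,5S)-5-[4-(benzyloxy)-3-methoxyphenyl]-3-{[4-(benzyloxy)-3-methoxyphenyl]methyl}-4-[(benzyloxy)methyl]oxolan-3-ol, via arylmagnesium bromide 12 (not isolated)
Conditions: 11, Mg, THF, rt; CuI (10 mol %), −30 °C; then 10, −30 → 0 °C; aq NH4Cl
Reagents that add atoms: none
Why: Copper-catalysed opening of the 2,2-disubstituted epoxide by the aryl Grignard reagent at its unhindered CH2 terminus (SN2), which attaches the second aryl ring as the benzyl group and leaves the configuration of the tertiary carbinol carbon untouched.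

Step 8
Reactants: 13 (3S,4R,5S)-5-[4-(benzyloxy)-3-methoxyphenyl]-3-{[4-(benzyloxy)-3-methoxyphenyl]methyl}-4-[(benzyloxy)methyl]oxolan-3-ol
Product: 14 (3S,4R,5S)-5-(4-hydroxy-3-methoxyphenyl)-3-[(4-hydroxy-3-methoxyphenyl)methyl]-4-(hydroxymethyl)oxolan-3-ol
Conditions: H2 (1 atm), Pd/C, EtOAc–MeOH, rt
Reagents that add atoms: none
Why: Hydrogenolysis of the three benzyl ethers over palladium under neutral conditions (acid is avoided because the C5 benzylic cation would cyclise onto the second arene), stopped at full debenzylation so that the cyclic benzylic C–O bond survives; no stereocentre is affected.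

**Compound list**
1 | 4-(benzyloxy)-3-methoxybenzaldehyde | COc1cc(C=O)ccc1OCc1ccccc1 | starting material
2 | 1-(benzyloxy)-4-(dimethoxymethyl)-2-methoxybenzene | COC(OC)c1ccc(OCc2ccccc2)c(OC)c1 | intermediate
3 | 4-(benzyloxy)but-2-yn-1-ol | OCC#CCOCc1ccccc1 | starting material
4 | 1-{[4-(benzyloxy)-3-methoxyphenyl](methoxy)methyl}-2,4,6-trimethylpyridin-1-ium trifluoromethanesulfonate (racemic) | COC(c1ccc(OCc2ccccc2)c(OC)c1)[n+]1c(C)cc(C)cc1C.[O-]S(=O)(=O)C(F)(F)F | intermediate
5 | 1-(benzyloxy)-4-({[4-(benzyloxy)but-2-yn-1-yl]oxy}(methoxy)methyl)-2-methoxybenzene (racemic at the acetal carbon) | COC(OCC#CCOCc1ccccc1)c1ccc(OCc2ccccc2)c(OC)c1 | intermediate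
6 | (2R)-2-[4-(benzyloxy)-3-methoxyphenyl]-3-[(benzyloxy)methyl]-4-methoxy-2,5-dihydrofuran | COC1=C(COCc2ccccc2)[C@@H](c2ccc(OCc3ccccc3)c(OC)c2)OC1 | intermediate
7 | (4S,5S)-5-[4-(benzyloxy)-3-methoxyphenyl]-4-[(benzyloxy)methyl]oxolan-3-one (cis) | O=C1CO[C@H](c2ccc(OCc3ccccc3)c(OC)c2)[C@@H]1COCc1ccccc1 | intermediate
8 | (4R,5S)-5-[4-(benzyloxy)-3-methoxyphenyl]-4-[(benzyloxy)methyl]oxolan-3-one (trans) | O=C1CO[C@H](c2ccc(OCc3ccccc3)c(OC)c2)[C@H]1COCc1ccccc1 | intermediate
9 | (2S,3R)-2-[4-(benzyloxy)-3-methoxyphenyl]-3-[(benzyloxy)methyl]-4-methylideneoxolane | C=C1CO[C@H](c2ccc(OCc3ccccc3)c(OC)c2)[C@H]1COCc1ccccc1 | intermediate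
10 | (3R,6S,7R)-6-[4-(benzyloxy)-3-methoxyphenyl]-7-[(benzyloxy)methyl]-1,5-dioxaspiro[2.4]heptane | C1O[C@@]12CO[C@H](c3ccc(OCc4ccccc4)c(OC)c3)[C@H]2COCc2ccccc2 | intermediate
11 | 1-(benzyloxy)-4-bromo-2-methoxybenzene | COc1cc(Br)ccc1OCc1ccccc1 | starting material
12 | [4-(benzyloxy)-3-methoxyphenyl]magnesium bromide | COc1cc([Mg]Br)ccc1OCc1ccccc1 | intermediate
13 | (3S,4R,5S)-5-[4-(benzyloxy)-3-methoxyphenyl]-3-{[4-(benzyloxy)-3-methoxyphenyl]methyl}-4-[(benzyloxy)methyl]oxolan-3-ol | COc1cc(C[C@@]2(O)CO[C@H](c3ccc(OCc4ccccc4)c(OC)c3)[C@H]2COCc2ccccc2)ccc1OCc1ccccc1 | intermediate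
14 | (3S,4R,5S)-5-(4-hydroxy-3-methoxyphenyl)-3-[(4-hydroxy-3-methoxyphenyl)methyl]-4-(hydroxymethyl)oxolan-3-ol | COc1cc(C[C@@]2(O)CO[C@H](c3ccc(O)c(OC)c3)[C@H]2CO)ccc1O | target

Total steps: 8. Longest linear sequence: 8 steps (1 → 14); 3 and 11 enter as building blocks in steps 2 and 7.

**Steps most likely to fail**

Step 3 (proposed new method). The ring closure may be outrun by a 1,5-hydride shift from the acetal C–H to the activated alkyne with fragmentation, by scrambling of the mixed acetal, or by loss of the benzyloxy group from the alkenylgold stage. The ion pair may also collapse with memory of the racemic acetal centre, which would give low enantioselectivity. The fallback uses known chemistry, sets out from 1 and returns at 8. Reduction of 1 (NaBH4, MeOH) gives [4-(benzyloxy)-3-methoxyphenyl]methanol F1. Its sodium alkoxide (NaH, THF) displaces chloride from methyl 4-chloroacetoacetate to give methyl 4-{[4-(benzyloxy)-3-methoxyphenyl]methoxy}-3-oxobutanoate F2. Diazo transfer (4-acetamidobenzenesulfonyl azide, Et3N, MeCN) gives methyl 4-{[4-(benzyloxy)-3-methoxyphenyl]methoxy}-2-diazo-3-oxobutanoate F3. A chiral dirhodium tetracarboxylate, Rh2(PTTL)4 as the enantiomer that a trial run dictates for the (2S,3R) product, in CH2Cl2 should insert the carbenoid into the benzylic C–H bond next to the ether oxygen (1,5-insertion, the same ring bond as in step 3), giving methyl (2S,3R)-2-[4-(benzyloxy)-3-methoxyphenyl]-4-oxooxolane-3-carboxylate F4. LiAlH4 (THF, 0 °C) reduces ester and ketone to (4S,5S)-5-[4-(benzyloxy)-3-methoxyphenyl]-4-(hydroxymethyl)oxolan-3-ol F5 (both C3 epimers). The primary hydroxyl is benzylated through the stannylene acetal (Bu2SnO; then BnBr, CsF) to give (4S,5S)-5-[4-(benzyloxy)-3-methoxyphenyl]-4-[(benzyloxy)methyl]oxolan-3-ol F6. Dess–Martin oxidation then gives ketone 8.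

Step 6. Facial selectivity may be insufficient, because the neighbouring benzyloxymethyl group shields its face only moderately, and the spiro-epoxide may open under acid. The fallback sets out from 9 and returns at 10. Dihydroxylation with the bulkier oxidant (OsO4 cat., NMO, acetone–H2O) on the same face should give (3R,4R,5S)-5-[4-(benzyloxy)-3-methoxyphenyl]-4-[(benzyloxy)methyl]-3-(hydroxymethyl)oxolan-3-ol F7, whose epimer is separable at the diol stage. Selective sulfonylation of the primary hydroxyl (TsCl, Et3N, DMAP) gives the primary 4-methylbenzenesulfonate of that diol F8, and K2CO3 in MeOH closes the epoxide 10 without touching the tertiary centre.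

Step 5. The basic ylide may enolise the ketone instead of adding to it, with loss of the β-benzyloxy group by elimination. The fallback sets out from 8 and returns at 9. Addition of the non-basic organocerium reagent (Me3SiCH2MgCl, CeCl3, THF, −78 °C) on the face opposite the benzyloxymethyl group gives (4R,5S)-5-[4-(benzyloxy)-3-methoxyphenyl]-4-[(benzyloxy)methyl]-3-[(trimethylsilyl)methyl]oxolan-3-ol F9. Peterson elimination (KH, THF) then gives 9.

**Further compounds**
F1 | step 3 | [4-(benzyloxy)-3-methoxyphenyl]methanol | COc1cc(CO)ccc1OCc1ccccc1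
F2 | step 3 | methyl 4-{[4-(benzyloxy)-3-methoxyphenyl]methoxy}-3-oxobutanoate | COC(=O)CC(=O)COCc1ccc(OCc2ccccc2)c(OC)c1
F3 | step 3 | methyl 4-{[4-(benzyloxy)-3-methoxyphenyl]methoxy}-2-diazo-3-oxobutanoate | COC(=O)C(=[N+]=[N-])C(=O)COCc1ccc(OCc2ccccc2)c(OC)c1
F4 | step 3 | methyl (2S,3R)-2-[4-(benzyloxy)-3-methoxyphenyl]-4-oxooxolane-3-carboxylate | O=C1CO[C@H](c2ccc(OCc3ccccc3)c(OC)c2)[C@H]1C(=O)OC
F5 | step 3 | (4S,5S)-5-[4-(benzyloxy)-3-methoxyphenyl]-4-(hydroxymethyl)oxolan-3-ol, both C3 epimers | OC1CO[C@H](c2ccc(OCc3ccccc3)c(OC)c2)[C@H]1CO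
F6 | step 3 | (4S,5S)-5-[4-(benzyloxy)-3-methoxyphenyl]-4-[(benzyloxy)methyl]oxolan-3-ol, both C3 epimers | OC1CO[C@H](c2ccc(OCc3ccccc3)c(OC)c2)[C@H]1COCc1ccccc1
F7 | step 6 | (3R,4R,5S)-5-[4-(benzyloxy)-3-methoxyphenyl]-4-[(benzyloxy)methyl]-3-(hydroxymethyl)oxolan-3-ol | OC[C@@]1(O)CO[C@H](c2ccc(OCc3ccccc3)c(OC)c2)[C@H]1COCc1ccccc1
F8 | step 6 | primary 4-methylbenzenesulfonate of the diol F7 | Cc1ccc(S(=O)(=O)OC[C@@]2(O)CO[C@H](c3ccc(OCc4ccccc4)c(OC)c3)[C@H]2COCc2ccccc2)cc1
F9 | step 5 | (4R,5S)-5-[4-(benzyloxy)-3-methoxyphenyl]-4-[(benzyloxy)methyl]-3-[(trimethylsilyl)methyl]oxolan-3-ol, hydroxyl cis to the benzyloxymethyl group | C[Si](C)(C)C[C@]1(O)CO[C@H](c2ccc(OCc3ccccc3)c(OC)c2)[C@H]1COCc1ccccc1
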